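**Retrosynthetic overview**
1. The target is a C20 labdane unit joined to a C5 butenolide unit. The butenolide is carried as a 3-substituted furan and unveiled last (singlet oxygen, then borohydride).
2. Key disconnection: the allylic CH2–CH(OH) bond. It is made by uniting two electrophilic carbons: the formyl carbon of furan-3-carbaldehyde (polarity reversed by silylcopper addition and a [1,2]-Brook shift) and the vinyl terminus of a stereorandom 4-alkyl-4-vinyl-1,3-dioxolan-2-one (π-allylpalladium, loss of CO2).
3. Enabling feature: the (Z)-2-ene-1,5-diol array HOCH2–C(alkyl)=CH–CH2–CH(OH)– attached to C3 of the five-membered heteroaromatic ring (later the β-carbon of the butenolide). The CH2O arm cis to the new bond is the O–CH2 edge of the carbonate ring. The aromatic ring carbon next to the carbinol carbon stabilises the α-silyloxy carbanion.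
4. The carbonate comes from (−)-sclareol by side-chain cleavage to the methyl ketone, dehydration to the tetrasubstituted ring B alkene, α-hydroxylation, vinyl addition and carbonylation.
5. Ring order: rings A and B come from the chiral pool, the dioxolanone is a temporary ring opened in the key step, and the purchased furan ring becomes the butenolide at the end.

Key step: step 6

Remark on numbering: labdane numbers are used for the C20 part (C8=C9 ring B alkene, C13 branch carbon, C16 the CH2O carbon, C14 the =CH, C15 the allylic CH2). R* = 2-[(4aS,8aS)-2,5,5,8a-tetramethyl-3,4,4a,5,6,7,8,8a-octahydronaphthalen-1-yl]ethyl.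
The carbene ligand enantiomer that delivers the (R)-carbinol is the one used; both enantiomers are equally available.

Step 1
Reactants: 1 (−)-sclareol, (13R)-labd-14-ene-8α,13-diol
Product: 2 8α-hydroxy-14,15-dinorlabdan-13-one
Conditions: KMnO4, acetone–H2O, 0 °C to rt
Reagents that add atoms: none
Why: Permanganate oxidative cleavage of the terminal vinyl group gives the α-hydroxy acid, which loses CO2 oxidatively to the methyl ketone, while the saturated decalin and the tertiary C8 alcohol are inert and all ring stereocentres come unchanged from the chiral pool.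

Step 2
Reactants: 2 8α-hydroxy-14,15-dinorlabdan-13-one
Product: 3 14,15-dinorlabd-8-en-13-one (tetrasubstituted C8=C9 alkene in ring B)
Conditions: PPh3, I2, CH2Cl2, rt
Reagents that add atoms: none
Why: The PPh3–I2 couple activates the tertiary C8 hydroxyl for E1-type dehydration and the HI formed should equilibrate the alkene isomers (and any cyclic enol ether) to the most substituted C8=C9 alkene (Zaitsev elimination), which removes the C8 and C9 stereocentres and leaves C5 and C10 untouched.

Step 3
Reactants: 3 14,15-dinorlabd-8-en-13-one
Product: 5 16-hydroxy-14,15-dinorlabd-8-en-13-one, via potassium enolate 4 (not isolated)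
Conditions: KHMDS, THF, −78 °C; then 2-(phenylsulfonyl)-3-phenyloxaziridine, −78 °C
Reagents that add atoms: 2-(phenylsulfonyl)-3-phenyloxaziridine (Davis oxaziridine), O=S(=O)(c1ccccc1)N1OC1c1ccccc1
Why: Kinetic deprotonation takes the unhindered methyl group and the enolate is hydroxylated by oxygen transfer from the N-sulfonyloxaziridine (Davis oxidation), a reagent that should not epoxidise the hindered tetrasubstituted alkene at this temperature; no stereocentre is formed.

Step 4
Reactants: 5 16-hydroxy-14,15-dinorlabd-8-en-13-one
Product: 6 labda-8,14-diene-13,16-diol (both C13 epimers)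
Conditions: vinylMgBr (2.5 equiv), THF, −78 to 0 °C
Reagents that add atoms: vinylmagnesium bromide, C=C[Mg]Br
Why: Grignard 1,2-addition to the ketone (the first equivalent is consumed by the hydroxyl group) gives the tertiary allylic alcohol; the new C13 centre forms without control, which is harmless because it is erased in step 6.

Step 5
Reactants: 6 labda-8,14-diene-13,16-diol
Product: 7 4-R*-4-vinyl-1,3-dioxolan-2-one (cyclic 13,16-carbonate of 6, both C13 epimers)
Conditions: 1,1'-carbonyldiimidazole, DMAP (cat.), CH2Cl2, rt to 40 °C
Reagents that add atoms: 1,1'-carbonyldiimidazole, O=C(n1ccnc1)n1ccnc1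
Why: Acyl transfer to the primary hydroxyl followed by 5-exo-trig closure by the tertiary hydroxyl gives the five-membered cyclic carbonate (carbonylation of a 1,2-diol) without touching any stereocentre.

Step 6
Reactants: 7 4-R*-4-vinyl-1,3-dioxolan-2-one; 8 furan-3-carbaldehyde
Product: 10 (2Z,5R)-5-[dimethyl(phenyl)silyloxy]-5-(furan-3-yl)-2-R*-pent-2-en-1-ol, via O-boryl silyl ether 9 (not isolated)
Conditions: PhMe2Si–Bpin (1.5 equiv), CuCl (10 mol %), trans-1,3-bis(2-isopropylphenyl)-4,5-diphenylimidazolinium tetrafluoroborate (12 mol %, one enantiomer), NaOtBu (25 mol %), Pd2(dba)3·CHCl3 (2.5 mol %), DPEphos (6 mol %), toluene, 25 °C; then H2O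
Reagents that add atoms: (dimethylphenylsilyl)boronic acid pinacol ester, C[Si](C)(c1ccccc1)B1OC(C)(C)C(C)(C)O1
Why: Proposed new method: zerovalent palladium ionises the tertiary allylic C13–O bond of 7, CO2 is lost and the freed C16 alkoxide folds back onto palladium to give a six-membered palladacycle (Pd, O, C16, C13, C14, C15) that holds the CH2O arm cis to C15, while the chiral carbene–copper silyl species adds to one face of aldehyde 8 and a [1,2]-Brook shift turns the former carbonyl carbon into a configurationally defined α-silyloxy(3-furyl)methylcopper nucleophile. Transmetalation onto the palladium alkoxide and reductive elimination at the unsubstituted terminus C15 forge the CH2–CH(OSi) bond, and the copper alkoxide set loose reacts with the silylboronate to give 9 and to regenerate the silylcopper species, so no stoichiometric base is needed. The closest known reaction types are the synergistic copper/palladium three-component coupling of aromatic aldehydes, silylboronates and aryl halides or acyclic allylic carbonates through α-silyloxybenzylcopper species, and the palladium-catalysed decarboxylative Z-selective substitution of 4-vinyl-1,3-dioxolan-2-ones by heteroatom nucleophiles; their merger on a vinyl cyclic carbonate is what is new. No ring is closed (the temporary dioxolanone ring is opened), the one new stereocentre (R) is fixed by the chiral carbene on copper in the silyl addition and carried through stereospecific Brook shift and transmetalation, and the uncontrolled C13 centre of 7 is erased. The step needs linear over branched coupling, Z over E geometry and carbonyl over allylic silylation: the fully substituted C13 terminus disfavours branched coupling and cannot swap its substituents because that would require a tertiary σ-bound palladium species, the O–Pd chelate presets the Z geometry, and the aromatic ring carbon next to the carbonyl group drives the Brook shift that makes the aldehyde the preferred silyl acceptor.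

Step 7
Reactants: 10 (2Z,5R)-5-[dimethyl(phenyl)silyloxy]-5-(furan-3-yl)-2-R*-pent-2-en-1-ol
Product: 11 (2Z,5R)-5-(furan-3-yl)-2-R*-pent-2-ene-1,5-diol
Conditions: K2CO3 (cat.), MeOH, 0 °C to rt
Reagents that add atoms: none
Why: Base-catalysed methanolysis cleaves the labile dimethylphenylsilyl ether (silyl ether solvolysis) under conditions that leave the acid-sensitive 3-furyl carbinol, both alkenes and the stereocentre untouched.

Step 8
Reactants: 11 (2Z,5R)-5-(furan-3-yl)-2-R*-pent-2-ene-1,5-diol
Product: 13 5-hydroxy-4-[(1R,3Z)-1-hydroxy-4-(hydroxymethyl)-6-(decalinyl)hex-3-enyl]furan-2(5H)-one (γ-hydroxybutenolide, both lactol epimers), via furan endoperoxide 12 (not isolated)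
Conditions: O2, Rose Bengal (cat.), iPr2NEt, CH2Cl2, hν (visible), −78 °C; then warm to rt
Reagents that add atoms: dioxygen, O=O
Why: Singlet oxygen should add across C2/C5 of the electron-rich furan in a (4+2) photooxygenation faster than it engages the alkenes at −78 °C, and the hindered amine removes the less hindered bridgehead proton (Kornblum–DeLaMare fragmentation), so the carbonyl ends up remote from the substituted ring carbon and the lactol carbon next to it; the lactol centre forms as a mixture and is removed in step 9.

Step 9
Reactants: 13 γ-hydroxybutenolide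
Product: 14 target, (R)-4-[(Z)-1-hydroxy-4-(hydroxymethyl)-6-((4aS,8aS)-2,5,5,8a-tetramethyl-3,4,4a,5,6,7,8,8a-octahydronaphthalen-1-yl)hex-3-enyl]furan-2(5H)-one
Conditions: NaBH4, EtOH, 0 °C; then 1 M HCl to pH 3
Reagents that add atoms: none
Why: Borohydride reduces the lactol carbon through its open formyl form and the ring recloses on acidification through the new primary hydroxyl, which is the one held cis to the carboxyl group (reductive lactonisation of a γ-hydroxybutenolide), while the conjugated lactone, the alkenes and the carbinol stereocentre are unaffected.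

**Compound list**
1 | (−)-sclareol | C[C@]12CCCC([C@@H]1CC[C@@]([C@@H]2CC[C@](C)(C=C)O)(C)O)(C)C | starting material
2 | 8α-hydroxy-14,15-dinorlabdan-13-one | C[C@]12CCCC([C@@H]1CC[C@@]([C@@H]2CCC(C)=O)(C)O)(C)C | intermediate
3 | 14,15-dinorlabd-8-en-13-one | CC1=C(CCC(C)=O)[C@@]2(C)CCCC(C)(C)[C@@H]2CC1 | intermediate
4 | potassium enolate of 3 (C13=C16) | CC1=C(CCC(=C)[O-])[C@@]2(C)CCCC(C)(C)[C@@H]2CC1.[K+] | intermediate
5 | 16-hydroxy-14,15-dinorlabd-8-en-13-one | CC1=C(CCC(=O)CO)[C@@]2(C)CCCC(C)(C)[C@@H]2CC1 | intermediate
6 | labda-8,14-diene-13,16-diol (both C13 epimers) | CC1=C(CCC(O)(CO)C=C)[C@@]2(C)CCCC(C)(C)[C@@H]2CC1 | intermediate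
7 | 4-R*-4-vinyl-1,3-dioxolan-2-one (both C13 epimers) | CC1=C(CCC3(C=C)COC(=O)O3)[C@@]2(C)CCCC(C)(C)[C@@H]2CC1 | intermediate
8 | furan-3-carbaldehyde | O=Cc1ccoc1 | starting material
9 | O-boryl silyl ether (C16–OBpin, carbinol–OSiMe2Ph, Z, R) | CC1=C(CC/C(=C/C[C@@H](O[Si](C)(C)c3ccccc3)c3ccoc3)COB3OC(C)(C)C(C)(C)O3)[C@@]2(C)CCCC(C)(C)[C@@H]2CC1 | intermediate
10 | (2Z,5R)-5-[dimethyl(phenyl)silyloxy]-5-(furan-3-yl)-2-R*-pent-2-en-1-ol | CC1=C(CC/C(=C/C[C@@H](O[Si](C)(C)c3ccccc3)c3ccoc3)CO)[C@@]2(C)CCCC(C)(C)[C@@H]2CC1 | intermediate
11 | (2Z,5R)-5-(furan-3-yl)-2-R*-pent-2-ene-1,5-diol | CC1=C(CC/C(=C/C[C@@H](O)c3ccoc3)CO)[C@@]2(C)CCCC(C)(C)[C@@H]2CC1 | intermediate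
12 | furan endoperoxide (2,3,7-trioxabicyclo[2.2.1]hept-5-ene) | CC1=C(CC/C(=C/C[C@@H](O)C3=CC4OOC3O4)CO)[C@@]2(C)CCCC(C)(C)[C@@H]2CC1 | intermediate
13 | γ-hydroxybutenolide (both lactol epimers) | CC1=C(CC/C(=C/C[C@@H](O)C3=CC(=O)OC3O)CO)[C@@]2(C)CCCC(C)(C)[C@@H]2CC1 | intermediate
14 | target CNP0224983.2 | CC1=C(CC/C(=C/C[C@@H](O)C2=CC(=O)OC2)CO)[C@@]2(C)CCCC(C)(C)[C@@H]2CC1 | target

Total step count: 9. Longest linear sequence: 9 steps (1 to 14).

**Steps most likely to fail**

Step 6. Four things may go wrong.
- The Brook shift on the electron-rich 3-furyl system may lag behind simple silyl carbinol formation.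
- The silylcopper species may attack the carbonate.
- The zwitterionic allylpalladium may be intercepted by the aldehyde oxygen.
- Geometry or enantiopurity may erode if transmetalation is slow.

The fallback joins the same two carbons at the alkene oxidation level by known chemistry only. It sets out from 3 and comes back at 11. Kinetic enolisation (KHMDS, PhNTf2, THF, −78 °C) gives the terminal enol triflate F1. Sonogashira coupling with trimethylsilylacetylene (Pd(PPh3)4, CuI, Et3N) gives the silylated enyne F2, and K2CO3/MeOH gives the terminal enyne F3. Hydrozirconation of the alkyne with Cp2Zr(H)Cl, transmetalation with Me2Zn and amino-alcohol-catalysed addition to 8 follow, using the enantiomer of 3-exo-morpholinoisoborneol that attacks the required face. This gives the (R,E)-dienyl carbinol F4. Nickel-catalysed 1,4-hydroboration (Ni(cod)2, PCy3, HBpin, toluene) places boron on the terminal CH2 and hydrogen on the carbon next to the carbinol. The product is the allylboronate F5, in which CH2B is cis to the chain and the hydroxyl is carried as its O-Bpin ether. NaOH/H2O2 then gives 11.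

Step 8. Ene-type photooxygenation of the tetrasubstituted ring B alkene or of the allylic alcohol alkene may compete with furan oxidation. Regiocontrol in the fragmentation of the endoperoxide may also be lost. The fallback avoids any electrophilic oxidant. It sets out from 11 and comes back at 14. Iridium-catalysed C–H borylation ([Ir(OMe)(cod)]2, 4,4'-di-tert-butyl-2,2'-bipyridine, B2pin2, THF) goes to the sterically free α-position C5 of the furan and gives the 5-boryl furan F6. Oxidation with NaBO3·4H2O in THF–H2O, followed by Et3N, converts the C–B carbon into the lactone carbonyl and tautomerises the ring to the conjugated butenolide 14.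

Step 2. The δ-hydroxy ketone may cyclise and dehydrate towards a cyclic enol ether. Equilibration to the tetrasubstituted alkene may also stay incomplete. The fallback separates elimination from isomerisation. It sets out from 2 and comes back at 3. Kinetic E2-type dehydration under basic conditions (SOCl2, pyridine, CH2Cl2, −78 to 0 °C) gives the exocyclic alkene ketone F7 together with the trisubstituted endocyclic alkene ketone F8. The mixture is then isomerised under thermodynamic control with catalytic I2 in refluxing toluene to 3.

**Further compounds**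
F1 | step 6 | 14,15-dinorlabda-8,13(16)-dien-13-yl triflate | CC1=C(CCC(=C)OS(=O)(=O)C(F)(F)F)[C@@]2(C)CCCC(C)(C)[C@@H]2CC1
F2 | step 6 | silylated enyne, 2-R*-4-(trimethylsilyl)but-1-en-3-yne | CC1=C(CCC(=C)C#C[Si](C)(C)C)[C@@]2(C)CCCC(C)(C)[C@@H]2CC1
F3 | step 6 | terminal enyne, 2-R*-but-1-en-3-yne | CC1=C(CCC(=C)C#C)[C@@]2(C)CCCC(C)(C)[C@@H]2CC1
F4 | step 6 | (1R,2E)-1-(furan-3-yl)-4-R*-penta-2,4-dien-1-ol | CC1=C(CCC(=C)/C=C/[C@@H](O)c3ccoc3)[C@@]2(C)CCCC(C)(C)[C@@H]2CC1
F5 | step 6 | allylboronate with CH2Bpin cis to the chain, carbinol as O-Bpin ether | CC1=C(CC/C(=C/C[C@@H](OB3OC(C)(C)C(C)(C)O3)c3ccoc3)CB3OC(C)(C)C(C)(C)O3)[C@@]2(C)CCCC(C)(C)[C@@H]2CC1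
F6 | step 8 | 5-boryl furan, (2Z,5R)-5-[5-(pinacolboryl)furan-3-yl]-2-R*-pent-2-ene-1,5-diol | CC1=C(CC/C(=C/C[C@@H](O)c3coc(B4OC(C)(C)C(C)(C)O4)c3)CO)[C@@]2(C)CCCC(C)(C)[C@@H]2CC1
F7 | step 2 | 14,15-dinorlabd-8(17)-en-13-one | C[C@]12CCCC([C@@H]1CCC(=C)[C@@H]2CCC(C)=O)(C)C
F8 | step 2 | 14,15-dinorlabd-7-en-13-one | C[C@]12CCCC([C@@H]1CC=C(C)[C@@H]2CCC(C)=O)(C)C
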